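Ring A of the target, with the C3 oxygen, one C4 methyl and the angular C10 methyl, is a latent 3-substituted 2,4-dimethylphenol whose para carbon is C10. The route rests on the C9–C10 disconnection. In one palladium-catalysed operation the phenolate attacks an allyl–palladium terminus through C10. This breaks the aromaticity, closes ring B, creates quaternary C10 and vinyl-bearing C9, and leaves a dienone from which the gem-dimethyl group and the trans ring fusion follow. The precursor 16 is the free phenol whose C5 carries a six-carbon chain ending in an (E)-allylic methyl carbonate. Its C8 oxygen is an (S)-configured silyl ether, set beforehand by catalytic asymmetric alkenylation.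

Key step: step 11

Remarks on the chemistry (valid for the whole route)
- **Numbering and configuration.** Labdane numbering is used throughout. α and β mean below and above the decalin drawn in the usual terpenoid orientation (ring A left, C10 at the top of the fusion). Read this way the target is 3α-OH, 5β-H, 7α-OH, 9β-H (side chain α) and 10α-CH3, that is (3R,5S,7R,9S,10R), with a 13Z double bond (C12 cis to C15). It is an enantio-labdane with a trans-decalin in which both hydroxyls and the side chain are equatorial.
- **C8 enters the key step as a silyl ether, not as a ketone.**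
  - An acyl group on the allyl complex would steer the nucleophile to the remote terminus C12.
  - The α-vinyl ketone formed would slip into conjugation in the basic medium and erase C9 and the vinyl handle.
  - Masking the ketone afterwards would need acid next to a dienone prone to dienone–phenol rearrangement.
  - The carbinol centre makes the key step diastereoselective, so leakage at C10 gives a separable diastereomer and not the enantiomer.
  - C8 becomes a ketone only in step 19, when C11–C12 is saturated.
- **The cross-conjugated dienone is not exposed to dissolving metal.** Its ketyl could re-aromatise by expelling the allylic C9, and the two-electron product is a dienolate that resists further reduction. C1=C2 is therefore removed first by a copper hydride (step 12).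

Step 1
Reactants: 1 2-bromo-1,3-dimethylbenzene
Product: 2 2-bromo-1,3-dimethyl-4-nitrobenzene
Conditions: HNO3 (65 %, 1.05 equiv), H2SO4, 0 °C
Reagents that add atoms: nitric acid, O[N+](=O)[O-]
Why: Electrophilic aromatic nitration in which both methyl groups direct to C4 (ortho to one, para to the other), while the only other kind of free position is meta to both, so one mononitro isomer should dominate.

Step 2
Reactants: 2 2-bromo-1,3-dimethyl-4-nitrobenzene
Product: 3 3-bromo-2,4-dimethylaniline
Conditions: H2 (1 atm), sulfided 5 % Pt/C, EtOAc, rt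
Reagents that add atoms: none
Why: Catalytic hydrogenation of a nitroarene over sulfided platinum, a catalyst poisoned enough to leave the aryl bromide untouched.

Step 3
Reactants: 3 3-bromo-2,4-dimethylaniline
Product: 5 3-bromo-2,4-dimethylphenol, via diazonium hydrogen sulfate 4 (not isolated)
Conditions: NaNO2, aq H2SO4, 0 °C; then added to boiling aq H2SO4/toluene
Reagents that add atoms: water, O; sodium nitrite, [Na+].[O-]N=O (outer nitrogen of 4 only); sulfuric acid, OS(=O)(=O)O (counter-ion of 4 only)
Why: Diazotisation followed by thermal hydrolysis of the diazonium salt (loss of N2 and capture by water), which tolerates the bromide and both methyl groups.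

Step 4
Reactants: 5 3-bromo-2,4-dimethylphenol
Product: 6 tert-butyl(3-bromo-2,4-dimethylphenoxy)dimethylsilane
Conditions: TBSCl, imidazole, DMF, rt
Reagents that add atoms: tert-butyldimethylsilyl chloride, CC(C)(C)[Si](C)(C)Cl
Why: Imidazole-promoted silylation hides the acidic OH from the organozinc step, and the aryl silyl ether can later be removed by fluoride in preference to alkyl silyl ethers.

Step 5
Reactants: 6 tert-butyl(3-bromo-2,4-dimethylphenoxy)dimethylsilane; 7 prop-2-en-1-ol (allyl alcohol)
Product: 8 3-[3-(tert-butyldimethylsilyloxy)-2,6-dimethylphenyl]propanal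
Conditions: Pd(OAc)2 (5 mol %), P(t-Bu)3·HBF4 (10 mol %), Cy2NMe, dioxane, 100 °C
Reagents that add atoms: none
Why: Heck reaction of an allylic alcohol, in which the aryl group adds to the terminal carbon, β-hydride elimination towards the carbinol carbon gives the enol and hence the aldehyde, and the bulky electron-rich phosphine lets a doubly ortho-substituted bromide react.

Step 6
Reactants: 8 3-[3-(tert-butyldimethylsilyloxy)-2,6-dimethylphenyl]propanal; 9 tert-butyldimethyl(prop-2-yn-1-yloxy)silane
Product: 12 (3S,4E)-6-(tert-butyldimethylsilyloxy)-1-[3-(tert-butyldimethylsilyloxy)-2,6-dimethylphenyl]hex-4-en-3-ol, via alkenyldicyclohexylborane 10 (not isolated), via alkenyl(methyl)zinc 11 (not isolated)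
Conditions: Cy2BH (from BH3·SMe2, cyclohexene), toluene, 0 °C → rt; Me2Zn, −78 °C; (+)-MIB (3-exo-morpholinoisoborneol, 5 mol %), then 8, −10 °C; aq NH4Cl
Reagents that add atoms: dicyclohexylborane, B(C1CCCCC1)C1CCCCC1 (boron and cyclohexyl groups of 10 only); dimethylzinc, C[Zn]C (zinc and methyl of 11 only)
Why: Syn hydroboration of the terminal alkyne fixes the E geometry, boron-to-zinc exchange gives the alkenylzinc, and the amino-alcohol-catalysed asymmetric 1,2-addition with the (+)-ligand delivers it to the Re face of the aldehyde, which sets C8 as S.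

Step 7
Reactants: 12 (3S,4E)-allylic alcohol
Product: 13 tert-butyl{3-[(3S,4E)-3,6-bis(tert-butyldimethylsilyloxy)hex-4-enyl]-2,4-dimethylphenoxy}dimethylsilane
Conditions: TBSCl, imidazole, DMF, rt
Reagents that add atoms: tert-butyldimethylsilyl chloride, CC(C)(C)[Si](C)(C)Cl
Why: Imidazole-promoted silylation of the secondary allylic alcohol, which touches no stereocentre.

Step 8
Reactants: 13 tris(silyl ether)
Product: 14 (2E,4S)-4-(tert-butyldimethylsilyloxy)-6-[3-(tert-butyldimethylsilyloxy)-2,6-dimethylphenyl]hex-2-en-1-ol
Conditions: camphorsulfonic acid (10 mol %), MeOH/CH2Cl2 1:1, 0 °C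
Reagents that add atoms: none
Why: Acid-catalysed methanolysis discriminates by steric access, so the primary silyl ether goes first, the secondary one is slower and the aryl silyl ether is the least acid-labile.

Step 9
Reactants: 14 primary allylic alcohol
Product: 15 (2E,4S)-4-(tert-butyldimethylsilyloxy)-6-[3-(tert-butyldimethylsilyloxy)-2,6-dimethylphenyl]hex-2-enyl methyl carbonate
Conditions: ClCO2Me, pyridine, CH2Cl2, 0 °C
Reagents that add atoms: methyl chloroformate, COC(=O)Cl
Why: Acylation of the primary alcohol with a chloroformate installs the leaving group that will also supply the base of the key step.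

Step 10
Reactants: 15 aryl-silylated allylic carbonate
Product: 16 (2E,4S)-4-(tert-butyldimethylsilyloxy)-6-(3-hydroxy-2,6-dimethylphenyl)hex-2-enyl methyl carbonate
Conditions: Bu4NF (1.0 equiv), AcOH (1.2 equiv), THF, 0 °C
Reagents that add atoms: none
Why: Fluoride cleaves the aryl silyl ether far faster than the hindered secondary alkyl one because phenoxide is the better leaving group, and the acetic acid buffer protects the carbonate from the liberated phenoxide.

Step 11
Reactants: 16 (2E,4S)-4-(tert-butyldimethylsilyloxy)-6-(3-hydroxy-2,6-dimethylphenyl)hex-2-enyl methyl carbonate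
Product: 17 (4aS,5S,6S)-6-(tert-butyldimethylsilyloxy)-5-ethenyl-1,4a-dimethyl-5,6,7,8-tetrahydronaphthalen-2(4aH)-one (cross-conjugated dienone; 8β-OTBS 9α-vinyl 10α-methyl)
Conditions: Pd2(dba)3·CHCl3 (2.5 mol %), PPh3 (12 mol %), CH2Cl2 (0.01 M), 25 °C
Reagents that add atoms: none
Why: Proposed new method: zerovalent palladium ionises the primary allylic carbonate of 16 to a syn-substituted η3-allyl complex of divalent palladium spanning C9, C11 and C12, and the methoxide left after loss of CO2 deprotonates the phenol, so electrophile and phenolate are generated together without added base. The phenolate attacks through its para carbon C10, anti to the metal, at the near terminus C9, which forms the C9–C10 bond and closes ring B in a 6-exo mode, whereas attack at C12 would be an 8-endo closure to a strained E-cyclooctene. The closest known reaction types are the palladium- and iridium-catalysed intramolecular allylic dearomatisations of para-tethered phenols to spirocyclohexadienones, the allylic Friedel–Crafts cyclisation of meta-tethered phenols at a free para position and the palladium-catalysed arylative dearomative cyclisation of meta-tethered 4-alkylphenols to fused dienones, but an allyl electrophile on a meta tether has not been joined to a blocked para carbon. C10 is controlled by the C8 stereocentre, because in the chair-like transition state the silyloxy group stays equatorial (an axial one would meet the C10 methyl in a 1,3-diaxial clash) and this decides which face of the flat phenolate the chain covers. C9 is controlled by the same chair, the syn-allyl unit lying equatorial and trans to the C8 oxygen, and a C9 epimer would in any case be levelled at ketone 28. The step needs para rather than ortho attack, secured by the larger para coefficient of the phenolate, by C4 being flanked on both sides (C3–O and C5) while C10 has the free C1–H next to it and by the greater stability of the cross-conjugated dienone; both carbons carry methyl so nothing can re-aromatise, O-allylation within the molecule is geometrically impossible and high dilution suppresses it between molecules.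

Step 12
Reactants: 17 cross-conjugated dienone
Product: 18 (4aS,5S,6S)-6-(tert-butyldimethylsilyloxy)-5-ethenyl-1,4a-dimethyl-4,4a,5,6,7,8-hexahydronaphthalen-2(3H)-one (4-methyl-Δ4-3-ketone)
Conditions: [(Ph3P)CuH]6 (0.4 equiv), H2O (5 equiv), degassed toluene, rt
Reagents that add atoms: none
Why: Copper hydride conjugate reduction delivers hydride to C1 of the disubstituted enone arm, while the tetrasubstituted C4=C5 arm and the isolated vinyl group are inert, so the reaction should stop at the enone without single-electron chemistry that could cleave C9–C10.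

Step 13
Reactants: 18 4-methyl-Δ4-3-ketone
Product: 20 (4aR,5S,6S,8aS)-6-(tert-butyldimethylsilyloxy)-5-ethenyl-1,1,4a-trimethyloctahydronaphthalen-2(1H)-one (trans-decalone; 5β-H), via lithium enolate 19 (not isolated)
Conditions: Li (2.5 equiv), t-BuOH (1.0 equiv), NH3/THF, −78 → −33 °C; isoprene; MeI (excess), −78 °C → rt
Reagents that add atoms: iodomethane, CI; lithium, [Li] (in 19 only)
Why: Dissolving-metal reductive alkylation of an enone, in which axial protonation of C5 on the face opposite the C10 methyl gives the trans-decalin and the regiodefined C3–C4 enolate 19 is methylated at C4 before it can equilibrate, with vinyl group and homoallylic silyl ether inert.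

Step 14
Reactants: 20 trans-decalone
Product: 21 (2R,4aR,5S,6S,8aS)-6-(tert-butyldimethylsilyloxy)-5-ethenyl-1,1,4a-trimethyldecahydronaphthalen-2-ol (3α-OH equatorial)
Conditions: NaBH4, MeOH/THF, 0 °C
Reagents that add atoms: none
Why: Borohydride reduction of a 4,4-dimethyl-3-decalone, where hydride enters axially on the face away from the axial C4 and C10 methyl groups and so gives the equatorial 3α-alcohol.

Step 15
Reactants: 21 3α-alcohol
Product: 22 3α-acetate of 21 (3α-OAc 5β-H 8β-OTBS 9α-vinyl 10α-methyl)
Conditions: Ac2O, DMAP, pyridine, rt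
Reagents that add atoms: acetic anhydride, CC(=O)OC(C)=O
Why: DMAP-catalysed acetylation distinguishes C3 from C8 for the later oxidation, and the acetate can be removed at the end by methanolysis, which cannot alter a methyl ester.

Step 16
Reactants: 23 methyl but-2-ynoate
Product: 24 methyl (Z)-3-iodobut-2-enoate
Conditions: NaI, AcOH, 115 °C
Reagents that add atoms: sodium iodide, [Na+].[I-]
Why: Conjugate hydroiodination of an ynoate, in which iodide adds to C3 and protonation occurs anti, so iodine and ester end up cis (Z).

Step 17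
Reactants: 22 vinyl acetate; 24 methyl (Z)-3-iodobut-2-enoate
Product: 26 methyl (13Z)-3α-acetoxy-8β-(tert-butyldimethylsilyloxy)-17-norlabd-13-en-15-oate (5β-H 9β-H 10α-methyl series), via B-alkyl-9-BBN adduct 25 (not isolated)
Conditions: 9-BBN dimer, THF, rt → 50 °C; then 24, Pd(dppf)Cl2·CH2Cl2 (5 mol %), AsPh3 (10 mol %), Cs2CO3, DMF/H2O, rt
Reagents that add atoms: 9-borabicyclo[3.3.1]nonane, B1C2CCCC1CCC2 (in 25 only)
Why: Hydroboration puts boron on the terminal C12 for steric reasons, and the B-alkyl Suzuki–Miyaura coupling proceeds with retention at the alkenyl iodide, so the Z geometry of 24 becomes the 13Z geometry.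

Step 18
Reactants: 26 silyl ether
Product: 27 methyl (13Z)-3α-acetoxy-8β-hydroxy-17-norlabd-13-en-15-oate
Conditions: 48 % aq HF, MeCN, rt
Reagents that add atoms: none
Why: Acidic fluoride cleaves the remaining silyl ether and spares both esters, and it is preferred to basic fluoride so that no C8 alkoxide can add to C13 of the enoate.

Step 19
Reactants: 27 C8 alcohol
Product: 28 methyl (13Z)-3α-acetoxy-8-oxo-17-norlabd-13-en-15-oate
Conditions: Dess–Martin periodinane, CH2Cl2, rt
Reagents that add atoms: none
Why: Dess–Martin oxidation gives the C8 ketone under neutral conditions, and since the equatorial side chain is the thermodynamic arrangement at the now epimerisable C9, brief exposure to DBU could level any C9 epimer carried from step 11.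

Step 20
Reactants: 28 C8 ketone
Product: 29 methyl (13Z)-3α-acetoxylabda-8(17),13-dien-15-oate
Conditions: Zn, CH2Br2, TiCl4 (reagent aged in THF at 5 °C), CH2Cl2, 0 °C → rt
Reagents that add atoms: dibromomethane, BrCBr
Why: Lombardo methylenation with the non-basic zinc/titanium methylene reagent attacks only the ketone, leaves both esters alone and neither epimerises C9 nor isomerises the Z enoate.

Step 21
Reactants: 29 8(17)-ene
Product: 30 methyl (13Z)-3α-acetoxy-7β-hydroxylabda-8(17),13-dien-15-oate (7-OH axial)
Conditions: SeO2 (0.3 equiv), t-BuOOH (5.5 M in decane), CH2Cl2, 0 °C → rt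
Reagents that add atoms: tert-butyl hydroperoxide, CC(C)(C)OO (terminal oxygen source); selenium dioxide, O=[Se]=O (oxygen carrier)
Why: Allylic hydroxylation with SeO2 (ene reaction at C17 with loss of the axial C7 hydrogen, then [2,3]-sigmatropic shift) restores the exocyclic double bond and places the oxygen axial, while the electron-poor enoate is far less reactive and C9–H is shielded by the side chain and quaternary C10.

Step 22
Reactants: 30 axial allylic alcohol
Product: 31 methyl (13Z)-3α-acetoxy-7-oxolabda-8(17),13-dien-15-oate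
Conditions: Dess–Martin periodinane, NaHCO3, CH2Cl2, 0 °C
Reagents that add atoms: none
Why: Buffered Dess–Martin oxidation erases the wrongly configured C7 centre, and the sensitive exo-methylene ketone is carried on at once.

Step 23
Reactants: 31 exo-methylene ketone
Product: 32 methyl (13Z)-3α-acetoxy-7α-hydroxylabda-8(17),13-dien-15-oate (7-OH equatorial)
Conditions: CeCl3·7H2O, NaBH4, MeOH, −78 → −40 °C
Reagents that add atoms: none
Why: Luche reduction adds hydride 1,2 and axially, on the β face that carries only the axial hydrogens at C5 and C9, which gives the equatorial 7α-alcohol.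

Step 24
Reactants: 32 3-acetate
Product: 33 methyl (3R,5S,7R,9S,10R,13Z)-3,7-dihydroxylabda-8(17),13-dien-15-oate (CNP0284783.1)
Conditions: K2CO3 (0.5 equiv), MeOH, rt → 40 °C
Reagents that add atoms: none
Why: Base-catalysed transesterification removes the acetate, while exchange at the methyl ester is degenerate and no stereocentre or double bond is affected.

Compound list
1 | 2-bromo-1,3-dimethylbenzene | Cc1cccc(C)c1Br | starting material
2 | 2-bromo-1,3-dimethyl-4-nitrobenzene | Cc1ccc([N+](=O)[O-])c(C)c1Br | intermediate
3 | 3-bromo-2,4-dimethylaniline | Cc1ccc(N)c(C)c1Br | intermediate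
4 | 3-bromo-2,4-dimethylbenzenediazonium hydrogen sulfate | Cc1ccc([N+]#N)c(C)c1Br.OS(=O)(=O)[O-] | intermediate (not isolated)
5 | 3-bromo-2,4-dimethylphenol | Cc1ccc(O)c(C)c1Br | intermediate
6 | tert-butyl(3-bromo-2,4-dimethylphenoxy)dimethylsilane | Cc1ccc(O[Si](C)(C)C(C)(C)C)c(C)c1Br | intermediate
7 | prop-2-en-1-ol | C=CCO | starting material
8 | 3-[3-(tert-butyldimethylsilyloxy)-2,6-dimethylphenyl]propanal | Cc1ccc(O[Si](C)(C)C(C)(C)C)c(C)c1CCC=O | intermediate
9 | tert-butyldimethyl(prop-2-yn-1-yloxy)silane | C#CCO[Si](C)(C)C(C)(C)C | starting material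
10 | (E)-[3-(tert-butyldimethylsilyloxy)prop-1-enyl]dicyclohexylborane | CC(C)(C)[Si](C)(C)OC/C=C/B(C1CCCCC1)C1CCCCC1 | intermediate (not isolated)
11 | (E)-[3-(tert-butyldimethylsilyloxy)prop-1-enyl](methyl)zinc | C[Zn]/C=C/CO[Si](C)(C)C(C)(C)C | intermediate (not isolated)
12 | (3S,4E)-6-(tert-butyldimethylsilyloxy)-1-[3-(tert-butyldimethylsilyloxy)-2,6-dimethylphenyl]hex-4-en-3-ol | Cc1ccc(O[Si](C)(C)C(C)(C)C)c(C)c1CC[C@H](O)/C=C/CO[Si](C)(C)C(C)(C)C | intermediate
13 | tert-butyl{3-[(3S,4E)-3,6-bis(tert-butyldimethylsilyloxy)hex-4-enyl]-2,4-dimethylphenoxy}dimethylsilane | Cc1ccc(O[Si](C)(C)C(C)(C)C)c(C)c1CC[C@H](O[Si](C)(C)C(C)(C)C)/C=C/CO[Si](C)(C)C(C)(C)C | intermediate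
14 | (2E,4S)-4-(tert-butyldimethylsilyloxy)-6-[3-(tert-butyldimethylsilyloxy)-2,6-dimethylphenyl]hex-2-en-1-ol | Cc1ccc(O[Si](C)(C)C(C)(C)C)c(C)c1CC[C@H](O[Si](C)(C)C(C)(C)C)/C=C/CO | intermediate
15 | (2E,4S)-4-(tert-butyldimethylsilyloxy)-6-[3-(tert-butyldimethylsilyloxy)-2,6-dimethylphenyl]hex-2-enyl methyl carbonate | Cc1ccc(O[Si](C)(C)C(C)(C)C)c(C)c1CC[C@H](O[Si](C)(C)C(C)(C)C)/C=C/COC(=O)OC | intermediate
16 | (2E,4S)-4-(tert-butyldimethylsilyloxy)-6-(3-hydroxy-2,6-dimethylphenyl)hex-2-enyl methyl carbonate | Cc1ccc(O)c(C)c1CC[C@H](O[Si](C)(C)C(C)(C)C)/C=C/COC(=O)OC | intermediate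
17 | (4aS,5S,6S)-6-(tert-butyldimethylsilyloxy)-5-ethenyl-1,4a-dimethyl-5,6,7,8-tetrahydronaphthalen-2(4aH)-one | O=C1C=C[C@@]2(C)[C@H](C=C)[C@@H](O[Si](C)(C)C(C)(C)C)CCC2=C1C | intermediate
18 | (4aS,5S,6S)-6-(tert-butyldimethylsilyloxy)-5-ethenyl-1,4a-dimethyl-4,4a,5,6,7,8-hexahydronaphthalen-2(3H)-one | O=C1CC[C@@]2(C)[C@H](C=C)[C@@H](O[Si](C)(C)C(C)(C)C)CCC2=C1C | intermediate
19 | lithium C3–C4 enolate of the 5β-H trans-decalone | [Li]OC=1CC[C@@]2(C)[C@H](C=C)[C@@H](O[Si](C)(C)C(C)(C)C)CC[C@@H]2C=1C | intermediate (not isolated)
20 | (4aR,5S,6S,8aS)-6-(tert-butyldimethylsilyloxy)-5-ethenyl-1,1,4a-trimethyloctahydronaphthalen-2(1H)-one | O=C1CC[C@@]2(C)[C@H](C=C)[C@@H](O[Si](C)(C)C(C)(C)C)CC[C@@H]2C1(C)C | intermediate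
21 | (2R,4aR,5S,6S,8aS)-6-(tert-butyldimethylsilyloxy)-5-ethenyl-1,1,4a-trimethyldecahydronaphthalen-2-ol | O[C@@H]1CC[C@@]2(C)[C@H](C=C)[C@@H](O[Si](C)(C)C(C)(C)C)CC[C@@H]2C1(C)C | intermediate
22 | 3α-acetate of 21 | CC(=O)O[C@@H]1CC[C@@]2(C)[C@H](C=C)[C@@H](O[Si](C)(C)C(C)(C)C)CC[C@@H]2C1(C)C | intermediate
23 | methyl but-2-ynoate | CC#CC(=O)OC | starting material
24 | methyl (Z)-3-iodobut-2-enoate | C/C(I)=C/C(=O)OC | intermediate
25 | C12 9-borabicyclo[3.3.1]nonan-9-yl adduct of 22 | CC(=O)O[C@@H]1CC[C@@]2(C)[C@H](CCB3C4CCCC3CCC4)[C@@H](O[Si](C)(C)C(C)(C)C)CC[C@@H]2C1(C)C | intermediate (not isolated)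
26 | methyl (13Z)-3α-acetoxy-8β-(tert-butyldimethylsilyloxy)-17-norlabd-13-en-15-oate | CC(=O)O[C@@H]1CC[C@@]2(C)[C@H](CC/C(C)=C\C(=O)OC)[C@@H](O[Si](C)(C)C(C)(C)C)CC[C@@H]2C1(C)C | intermediate
27 | methyl (13Z)-3α-acetoxy-8β-hydroxy-17-norlabd-13-en-15-oate | CC(=O)O[C@@H]1CC[C@@]2(C)[C@H](CC/C(C)=C\C(=O)OC)[C@@H](O)CC[C@@H]2C1(C)C | intermediate
28 | methyl (13Z)-3α-acetoxy-8-oxo-17-norlabd-13-en-15-oate | CC(=O)O[C@@H]1CC[C@@]2(C)[C@H](CC/C(C)=C\C(=O)OC)C(=O)CC[C@@H]2C1(C)C | intermediate
29 | methyl (13Z)-3α-acetoxylabda-8(17),13-dien-15-oate | CC(=O)O[C@@H]1CC[C@@]2(C)[C@H](CC/C(C)=C\C(=O)OC)C(=C)CC[C@@H]2C1(C)C | intermediate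
30 | methyl (13Z)-3α-acetoxy-7β-hydroxylabda-8(17),13-dien-15-oate | CC(=O)O[C@@H]1CC[C@@]2(C)[C@H](CC/C(C)=C\C(=O)OC)C(=C)[C@@H](O)C[C@@H]2C1(C)C | intermediate
31 | methyl (13Z)-3α-acetoxy-7-oxolabda-8(17),13-dien-15-oate | CC(=O)O[C@@H]1CC[C@@]2(C)[C@H](CC/C(C)=C\C(=O)OC)C(=C)C(=O)C[C@@H]2C1(C)C | intermediate
32 | methyl (13Z)-3α-acetoxy-7α-hydroxylabda-8(17),13-dien-15-oate | CC(=O)O[C@@H]1CC[C@@]2(C)[C@H](CC/C(C)=C\C(=O)OC)C(=C)[C@H](O)C[C@@H]2C1(C)C | intermediate
33 | methyl (3R,5S,7R,9S,10R,13Z)-3,7-dihydroxylabda-8(17),13-dien-15-oate | C=C1[C@H](O)C[C@@H]2C(C)(C)[C@H](O)CC[C@@]2(C)[C@@H]1CC/C(C)=C\C(=O)OC | target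

Total step count: 24. Longest linear sequence: 23 (steps 1–15 and 17–24; step 16 is the side branch).

Steps most likely to fail

1. **Step 11.** Several things may go wrong.
   - The allyl complex may lose the C8 proton and collapse to a diene.
   - The phenolate may attack through the ortho carbon C4, or through oxygen between molecules.
   - The relay of configuration from C8 to C10 may be weak.

   The fallback keeps the C9–C10 bond but reverses its polarity with known chemistry. It sets out from 15 and returns at 17. Palladium-catalysed silylation of the allylic carbonate with Me3SiSiMe3 (Pd2(dba)3·CHCl3, DMF, 60 °C) should give the linear (E)-allyltrimethylsilane F1. Buffered Bu4NF then frees the phenol to give the allylsilane phenol F2. Oxidation with PhI(OAc)2 in (CF3)2CHOH at 0 °C makes the phenol the electrophile, and its methyl-bearing para carbon is captured by the γ-carbon C9 of the allylsilane with loss of the silyl group, through the same chair, to give 17. Oxidative para-allylation of 4-alkylphenols by allylsilanes and ring-forming capture of an oxidised phenol by a tethered allylsilane are both established reactions.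

2. **Step 21.** The oxidation may pick the tertiary C9–H or the allylic positions of the side chain, or run on unevenly to the ketone. The fallback places the oxygen on C7 before the methylene group is made. It sets out from 28 and returns at 30. Kinetic deprotonation with LiN(SiMe3)2 in the presence of Et3SiCl (THF, −78 °C) should give the C7–C8 triethylsilyl enol ether F3. Rubottom oxidation (mCPBA, NaHCO3, CH2Cl2) on the β face, away from the C10 methyl, gives after silyl migration the 7β-(triethylsilyloxy) ketone F4. Methylenation with Zn, CH2Br2 and TiCl4 gives the 7β-(triethylsilyloxy) 8(17)-ene F5. HF·pyridine then releases 30.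

3. **Step 5.** Migratory insertion at the doubly ortho-substituted arylpalladium species may be too slow, so that reduction of the bromide, branched arylation or incomplete chain walking take over. The fallback replaces the Heck reaction by an sp2–sp3 cross-coupling. It sets out from 6 and returns at 8. Negishi coupling with commercial [2-(1,3-dioxolan-2-yl)ethyl]zinc bromide (Pd(OAc)2, SPhos, THF, 60 °C) should give the dioxolane F6. Hydrolysis with 1 M HCl in THF, which the aryl silyl ether tolerates, gives 8.

Further compounds
F1 | step 11 | tert-butyl{3-[(3S,4E)-3-(tert-butyldimethylsilyloxy)-6-(trimethylsilyl)hex-4-enyl]-2,4-dimethylphenoxy}dimethylsilane | Cc1ccc(O[Si](C)(C)C(C)(C)C)c(C)c1CC[C@H](O[Si](C)(C)C(C)(C)C)/C=C/C[Si](C)(C)C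
F2 | step 11 | 3-[(3S,4E)-3-(tert-butyldimethylsilyloxy)-6-(trimethylsilyl)hex-4-enyl]-2,4-dimethylphenol | Cc1ccc(O)c(C)c1CC[C@H](O[Si](C)(C)C(C)(C)C)/C=C/C[Si](C)(C)C
F3 | step 21 | methyl (13Z)-3α-acetoxy-8-(triethylsilyloxy)-17-norlabda-7,13-dien-15-oate | CC(=O)O[C@@H]1CC[C@@]2(C)[C@H](CC/C(C)=C\C(=O)OC)C(O[Si](CC)(CC)CC)=CC[C@@H]2C1(C)C
F4 | step 21 | methyl (13Z)-3α-acetoxy-8-oxo-7β-(triethylsilyloxy)-17-norlabd-13-en-15-oate | CC(=O)O[C@@H]1CC[C@@]2(C)[C@H](CC/C(C)=C\C(=O)OC)C(=O)[C@@H](O[Si](CC)(CC)CC)C[C@@H]2C1(C)C
F5 | step 21 | methyl (13Z)-3α-acetoxy-7β-(triethylsilyloxy)labda-8(17),13-dien-15-oate | CC(=O)O[C@@H]1CC[C@@]2(C)[C@H](CC/C(C)=C\C(=O)OC)C(=C)[C@@H](O[Si](CC)(CC)CC)C[C@@H]2C1(C)C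
F6 | step 5 | tert-butyl{3-[2-(1,3-dioxolan-2-yl)ethyl]-2,4-dimethylphenoxy}dimethylsilane | Cc1ccc(O[Si](C)(C)C(C)(C)C)c(C)c1CCC1OCCO1
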